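**Target:** CNP0113604.1 = (1Z,2S,3aR,5S,6S,7S,7aR)-2-acetoxy-1-ethylidene-5-hydroxy-4-methylidene-7-(propan-2-yl)octahydro-1H-inden-6-yl (2Z)-2-methylbut-2-enoate. It is a trans-hydrindane with H-7a, 7-isopropyl, 6-O-angeloyl and 2-OAc on one face and H-3a and 5-OH on the other.

**Retrosynthetic overview**
1. Target ⇐ trans-diaxial opening of a 5α,6α-vinyl epoxide by angelic acid at C6; C2 acetate ⇐ catalyst-controlled reduction of a (Z)-1-ethylidene-2-ketone.
2. (Z)-Ethylidene ketone ⇐ deacetylative ethylidenation of a 1-acetyl-hydrindan-2-one with acetaldehyde.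
3. Key step: ring contraction of ring B of a cadinane-type trans-octalin (cyclohexene → 2-acetylcyclopentanone by ozonolysis and Claisen reclosure); the extruded ring carbon becomes the acetyl group and the trans ring fusion is kept.
4. trans-Octalone ⇐ Diels–Alder reaction of (S)-cryptone with isoprene; ring A enone ⇐ dehydrogenation, then nucleophilic epoxidation.
5. Ring order: ring A (Michael/aldol annulation) → ring B (Diels–Alder) → five-membered ring (contraction of ring B).

Convention (one line): ring-contracted compounds carry the hydrindane numbering of the target (C1–C3, C3a, C4–C7, C7a); β = face of H-7a, α = face of H-3a; the absolute sense is fixed by C7 from (S)-cryptone and is as in the SMILES; a one-flask telescoped sequence counts as one step.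

**Route**

Step 1
Reactants: 1 3-methylbutanal; 2 but-3-en-2-one
Product: 4 (S)-cryptone [(4S)-4-(propan-2-yl)cyclohex-2-en-1-one], via keto aldehyde 3 (not isolated)
Conditions: (S)-2-(methoxydiphenylmethyl)pyrrolidine (5 mol%), ethyl 3,4-dihydroxybenzoate (20 mol%), neat, 4 °C; then KOH, Bu4NOH (cat.), Et2O/THF/H2O, reflux
Reagents that add atoms: none
Why: Enamine-catalysed Michael addition, in which the diarylmethyl group shields one face of the E-enamine so that the 2S aldehyde (future C7) forms, followed by intramolecular aldol condensation (Robinson-type annulation).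

Step 2
Reactants: 4 (S)-cryptone; 5 2-methylbuta-1,3-diene
Product: 7 trans-fused octalone (4S,4aS,8aR), via cis-fused adduct 6 (not isolated)
Conditions: AlCl3 (25 mol%), toluene, 23 °C; then NaOMe (20 mol%), MeOH, 23 °C
Reagents that add atoms: none
Why: Lewis-acid-catalysed Diels–Alder reaction in which isoprene adds anti to the isopropyl group (sets C7a) with para orientation (methyl-bearing alkene carbon next to the CH2 on C7a), after which methoxide epimerises C3a, α to the ketone, to the more stable trans-fused octalone.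

Step 3
Reactants: 7 trans-fused octalone
Product: 9 ring A enone (4R,4aS,8aR), via silyl enol ether 8 (not isolated)
Conditions: LiN(SiMe3)2, Me3SiCl, THF, −78 °C; then Pd(OAc)2 (10 mol%), O2 (1 atm), DMSO, 23 °C
Reagents that add atoms: none
Why: Kinetic enolisation toward the CH2 rather than the ring-fusion methine, then Saegusa–Ito dehydrogenation with oxygen as terminal oxidant; no stereocentre is touched.

Step 4
Reactants: 9 ring A enone
Product: 10 epoxy ketone (2R,3R,4S,4aS,8aR)
Conditions: H2O2 (30% aq.), NaOH (0.2 equiv), MeOH, 0 °C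
Reagents that add atoms: hydrogen peroxide OO
Why: Weitz–Scheffer nucleophilic epoxidation of the only enone, in which hydroperoxide adds to C6 on the face opposite the neighbouring isopropyl group and the axial H-7a, giving the 5α,6α-epoxide with the C5 oxygen already in its final configuration.

Step 5
Reactants: 10 epoxy ketone
Product: 11 ring B seco keto ester
Conditions: O3, NaOH, MeOH/CH2Cl2 (1:4), −78 °C
Reagents that add atoms: ozone [O-][O+]=O; methanol CO
Why: Ozonolysis of the only C=C in methanolic base, which converts the CH= terminus directly into the methyl ester and the methyl-bearing carbon into the methyl ketone; no stereocentre is touched.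

Step 6
Reactants: 11 ring B seco keto ester
Product: 12 1α-acetyl-5α,6α-epoxy-7β-isopropyl-trans-hydrindane-2,4-dione
Conditions: KOtBu (2.2 equiv), THF, 0 °C to 23 °C; then aq. NH4Cl
Reagents that add atoms: none
Why: Ring contraction of ring B (six to five) completed by a Dieckmann-type Claisen condensation, in which the internal ketone enolate (C1) attacks the ester five-exo and the product is drained as its stable β-diketonate while C3a and C7a stay untouched (C1 is epimerisable and one epimer is drawn).

Step 7
Reactants: 12 1α-acetyl-5α,6α-epoxy-7β-isopropyl-trans-hydrindane-2,4-dione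
Product: 13 1α-acetyl-5α,6α-epoxy-7β-isopropyl-4-methylidene-trans-hydrindan-2-one
Conditions: Ph3PCH3Br (3.2 equiv), KN(SiMe3)2 (3.0 equiv), THF, 0 °C to 23 °C
Reagents that add atoms: methylenetriphenylphosphorane C=P(c1ccccc1)(c1ccccc1)c1ccccc1
Why: Wittig methylenation in which the first equivalent of ylide deprotonates the β-diketone, masking both of its carbonyls as the enolate, so that only the activated epoxy ketone at C4 is olefinated.

Step 8
Reactants: 13 1α-acetyl-5α,6α-epoxy-7β-isopropyl-4-methylidene-trans-hydrindan-2-one; 14 acetaldehyde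
Product: 15 (1Z)-5α,6α-epoxy-1-ethylidene-7β-isopropyl-4-methylidene-trans-hydrindan-2-one
Conditions: LiN(SiMe3)2 (1.05 equiv), THF, −78 °C; CH3CHO (3 equiv), −78 to 0 °C; then DBU (20 mol%), 23 °C
Reagents that add atoms: none
Why: Proposed new method: deacetylative ethylidenation of a ring-fused 2-acetylcyclopentanone with an enolisable aldehyde, in which the lithium enolate of 13 adds to acetaldehyde, the aldolate attacks the exocyclic acetyl group through a spiro four-membered lactol (less strained than the ring-fused lactol that attack at C2 would need, so the ring ketone is kept), collapse gives the C2 enolate of a β-acetoxy ketone that expels acetate (E1cB), and DBU equilibrates the exocyclic enone to the Z isomer because an E methyl would clash with C7a and the C7 isopropyl group; the closest known reaction type is the deacylative (retro-Claisen) α-methylenation of 2-acyl lactones and β-keto esters with formaldehyde.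

Step 9
Reactants: 15 (1Z)-5α,6α-epoxy-1-ethylidene-7β-isopropyl-4-methylidene-trans-hydrindan-2-one
Product: 16 (1Z)-5α,6α-epoxy-1-ethylidene-7β-isopropyl-4-methylidene-trans-hydrindan-2β-ol
Conditions: (R)-1-methyl-3,3-diphenyltetrahydro-1H,3H-pyrrolo[1,2-c][1,3,2]oxazaborole (20 mol%), catecholborane (1.5 equiv), toluene, −78 °C
Reagents that add atoms: none
Why: Corey–Bakshi–Shibata reduction in which, with the alkylidene-bearing C1 as the large and the C3 methylene as the small substituent, the R-configured oxazaborolidine delivers hydride to the α face and sets the 2S (2β) alcohol under catalyst control, while catecholborane at −78 °C leaves the vinyl epoxide alone.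

Step 10
Reactants: 16 (1Z)-5α,6α-epoxy-1-ethylidene-7β-isopropyl-4-methylidene-trans-hydrindan-2β-ol
Product: 17 (1Z)-5α,6α-epoxy-1-ethylidene-7β-isopropyl-4-methylidene-trans-hydrindan-2β-yl acetate
Conditions: Ac2O, pyridine, DMAP (5 mol%), CH2Cl2, 0 °C
Reagents that add atoms: acetic anhydride CC(=O)OC(C)=O
Why: DMAP-catalysed acetylation of the only free hydroxyl, with retention at C2.

Step 11
Reactants: 17 (1Z)-5α,6α-epoxy-1-ethylidene-7β-isopropyl-4-methylidene-trans-hydrindan-2β-yl acetate; 18 angelic acid
Product: 19 target CNP0113604.1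
Conditions: 18 (3 equiv), Cs2CO3 (0.3 equiv), DMF, 55 °C
Reagents that add atoms: none
Why: SN2 opening of the epoxide by angelate under Fürst–Plattner control, in which only attack at C6 from the β face passes through a chair-like trans-diaxial transition state, so that C6 is inverted (6β-angelate) and the 5α-hydroxyl is left, while weakly basic conditions suppress ionisation at allylic C5 and angelate-to-tiglate isomerisation.

**Compound list**
1 | 3-methylbutanal | CC(C)CC=O | starting material
2 | but-3-en-2-one (methyl vinyl ketone) | CC(=O)C=C | starting material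
3 | (2S)-5-oxo-2-(propan-2-yl)hexanal | CC(=O)CC[C@@H](C(C)C)C=O | intermediate
4 | (4S)-4-(propan-2-yl)cyclohex-2-en-1-one, (S)-cryptone | O=C1CC[C@@H](C(C)C)C=C1 | intermediate
5 | 2-methylbuta-1,3-diene (isoprene) | C=CC(C)=C | starting material
6 | (4S,4aS,8aS)-6-methyl-4-(propan-2-yl)-3,4,4a,5,8,8a-hexahydronaphthalen-1(2H)-one, cis-fused | O=C1CC[C@@H](C(C)C)[C@@H]2CC(C)=CC[C@H]12 | intermediate
7 | (4S,4aS,8aR)-6-methyl-4-(propan-2-yl)-3,4,4a,5,8,8a-hexahydronaphthalen-1(2H)-one, trans-fused | O=C1CC[C@@H](C(C)C)[C@@H]2CC(C)=CC[C@@H]12 | intermediate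
8 | trimethylsilyl enol ether of 7 (C1–C2 enol double bond, octalone numbering) | C[Si](C)(C)OC1=CC[C@@H](C(C)C)[C@@H]2CC(C)=CC[C@@H]12 | intermediate
9 | (4R,4aS,8aR)-6-methyl-4-(propan-2-yl)-4a,5,8,8a-tetrahydronaphthalen-1(4H)-one | O=C1C=C[C@@H](C(C)C)[C@@H]2CC(C)=CC[C@@H]12 | intermediate
10 | (2R,3R,4S,4aS,8aR)-2,3-epoxy-6-methyl-4-(propan-2-yl)-3,4,4a,5,8,8a-hexahydronaphthalen-1(2H)-one (epoxide trans to isopropyl) | O=C1[C@@H]3O[C@@H]3[C@@H](C(C)C)[C@@H]2CC(C)=CC[C@@H]12 | intermediate
11 | methyl 2-[3,4-epoxy-2-oxo-6-(2-oxopropyl)-5-(propan-2-yl)cyclohexyl]acetate, configurations as in 10 | O=C1[C@@H]3O[C@@H]3[C@@H](C(C)C)[C@H](CC(C)=O)[C@H]1CC(=O)OC | intermediate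
12 | 1α-acetyl-5α,6α-epoxy-7β-isopropyl-trans-hydrindane-2,4-dione (C1 epimerisable, one epimer drawn) | O=C1[C@@H]3O[C@@H]3[C@@H](C(C)C)[C@@H]2[C@H](C(C)=O)C(=O)C[C@@H]12 | intermediate
13 | 1α-acetyl-5α,6α-epoxy-7β-isopropyl-4-methylidene-trans-hydrindan-2-one | C=C1[C@@H]3O[C@@H]3[C@@H](C(C)C)[C@@H]2[C@H](C(C)=O)C(=O)C[C@@H]12 | intermediate
14 | acetaldehyde | CC=O | starting material
15 | (1Z)-5α,6α-epoxy-1-ethylidene-7β-isopropyl-4-methylidene-trans-hydrindan-2-one | C=C1[C@@H]3O[C@@H]3[C@@H](C(C)C)[C@@H]2/C(=C/C)C(=O)C[C@@H]12 | intermediate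
16 | (1Z)-5α,6α-epoxy-1-ethylidene-7β-isopropyl-4-methylidene-trans-hydrindan-2β-ol | C=C1[C@@H]3O[C@@H]3[C@@H](C(C)C)[C@@H]2/C(=C/C)[C@@H](O)C[C@@H]12 | intermediate
17 | (1Z)-5α,6α-epoxy-1-ethylidene-7β-isopropyl-4-methylidene-trans-hydrindan-2β-yl acetate | C=C1[C@@H]3O[C@@H]3[C@@H](C(C)C)[C@@H]2/C(=C/C)[C@@H](OC(C)=O)C[C@@H]12 | intermediate
18 | angelic acid, (2Z)-2-methylbut-2-enoic acid | C/C=C(/C)C(=O)O | starting material
19 | CNP0113604.1, (1Z,2S,3aR,5S,6S,7S,7aR)-2-acetoxy-1-ethylidene-5-hydroxy-4-methylidene-7-(propan-2-yl)octahydro-1H-inden-6-yl (2Z)-2-methylbut-2-enoate | C=C1[C@H](O)[C@@H](OC(=O)/C(C)=C\C)[C@@H](C(C)C)[C@@H]2/C(=C/C)[C@@H](OC(C)=O)C[C@@H]12 | target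

**Step count:** 11 steps in total; the longest linear sequence is 11 steps (1 and 2 to 19).

**Three steps most likely to fail**

Step 8 (proposed new step). Risks are retro-Claisen opening of the ring ketone instead of acetyl transfer, and self-condensation of acetaldehyde. Fallback with known chemistry, setting out from 13 and returning at 15: deacylative diazo transfer (4-acetamidobenzenesulfonyl azide, Et3N, MeCN) removes the acetyl group and gives 1-diazo-5α,6α-epoxy-7β-isopropyl-4-methylidene-trans-hydrindan-2-one F1. Catalytic carbonyl olefination of acetaldehyde 14 with F1 (PPh3, chloro(5,10,15,20-tetraphenylporphyrinato)iron 1 mol%, toluene, 80 °C) then proceeds through the acyl-stabilised ylide. It gives 15 together with its (1E)-isomer F2, which DBU equilibrates to 15.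

Step 11. The risk is attack of angelate at allylic C5 (or at the exocyclic CH2) instead of C6. Fallback, setting out from 12 and returning at 19: keep the epoxy ketone and open it before methylenation, where the electronic preference (β-carbon of an α,β-epoxy ketone) and the diaxial preference both point to C6.
- Ethylidenation of 12 as in step 8 (or by the diazo route above) gives (1Z)-5α,6α-epoxy-1-ethylidene-7β-isopropyl-trans-hydrindane-2,4-dione F4.
- Oxazaborolidine-catalysed reduction as in step 9 (the doubly α-branched epoxy ketone reacts far more slowly) gives the 2β-alcohol F5.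
- Acetylation gives the 2β-acetate F6.
- Angelic acid 18 with catalytic p-toluenesulfonic acid opens the epoxide at C6 and gives (1Z)-2β-acetoxy-6β-angeloyloxy-1-ethylidene-5α-hydroxy-7β-isopropyl-trans-hydrindan-4-one F7.
- Non-basic methylenation with Zn, CH2Br2 and TiCl4 gives 19.

Step 9. The risk is that the substrate bias at C2 overrides the catalyst, or that borane attacks the vinyl epoxide. Fallback, setting out from 15 and returning at 17: NaBH4 with CeCl3·7H2O (MeOH, −78 °C) gives the substrate-preferred alcohol. If this is the 2α-epimer of 16, F3, Mitsunobu esterification with acetic acid (PPh3, diisopropyl azodicarboxylate, THF, inversion at C2) gives acetate 17 directly.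

**Further compounds**
F1 | step 8 | 1-diazo-5α,6α-epoxy-7β-isopropyl-4-methylidene-trans-hydrindan-2-one | C=C1[C@@H]3O[C@@H]3[C@@H](C(C)C)[C@@H]2C(=[N+]=[N-])C(=O)C[C@@H]12
F2 | step 8 | (1E)-5α,6α-epoxy-1-ethylidene-7β-isopropyl-4-methylidene-trans-hydrindan-2-one | C=C1[C@@H]3O[C@@H]3[C@@H](C(C)C)[C@@H]2/C(=C\C)C(=O)C[C@@H]12
F3 | step 9 | (1Z)-5α,6α-epoxy-1-ethylidene-7β-isopropyl-4-methylidene-trans-hydrindan-2α-ol | C=C1[C@@H]3O[C@@H]3[C@@H](C(C)C)[C@@H]2/C(=C/C)[C@H](O)C[C@@H]12
F4 | step 11 | (1Z)-5α,6α-epoxy-1-ethylidene-7β-isopropyl-trans-hydrindane-2,4-dione | O=C1[C@@H]3O[C@@H]3[C@@H](C(C)C)[C@@H]2/C(=C/C)C(=O)C[C@@H]12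
F5 | step 11 | (1Z)-5α,6α-epoxy-1-ethylidene-2β-hydroxy-7β-isopropyl-trans-hydrindan-4-one | O=C1[C@@H]3O[C@@H]3[C@@H](C(C)C)[C@@H]2/C(=C/C)[C@@H](O)C[C@@H]12
F6 | step 11 | (1Z)-5α,6α-epoxy-1-ethylidene-7β-isopropyl-4-oxo-trans-hydrindan-2β-yl acetate | O=C1[C@@H]3O[C@@H]3[C@@H](C(C)C)[C@@H]2/C(=C/C)[C@@H](OC(C)=O)C[C@@H]12
F7 | step 11 | (1Z)-2β-acetoxy-6β-angeloyloxy-1-ethylidene-5α-hydroxy-7β-isopropyl-trans-hydrindan-4-one | O=C1[C@H](O)[C@@H](OC(=O)/C(C)=C\C)[C@@H](C(C)C)[C@@H]2/C(=C/C)[C@@H](OC(C)=O)C[C@@H]12
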